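**Plan**

- Cuts: C11–C12 (alkenyl to carbinol), then the O–C7 bond of the lactone (oxygen excised, leaving a 2-cyclopropylcycloheptanone), then C8–C9/C9–C10 (methylene transfer to an E-dienol), C7–C8 (Heck) and C13–C14 (acetylide plus dienal).
- Enabling feature: in the oxocan-2-one ring every carbon is unbranched except C7, and C7 is the carbon bound to the ring oxygen. That O–C7 bond is what forms when the substituted α-carbon of a 2-substituted cycloheptanone shifts from the carbonyl carbon to oxygen.
- Forward order: the purchased seven-membered carbocycle receives the C8–C11 arm, the cyclopropane is built second, the carbocycle is expanded to the eight-membered lactone third, and the C12–C22 chain is joined last at C11.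
- Stereochemistry: C8/C10 from a tartramide-dioxaborolane-controlled Simmons–Smith reaction; C7 from IpcBH2 hydroboration, carried through the oxygen insertion with retention; C14 from a lipase resolution; C11 from an amino-alcohol-controlled alkenylzinc addition.
- Alkene geometry: the Z,Z-diene is bought; the E-alkene comes from syn hydroboration of a terminal alkyne.

Key step: step 8

Assumption: atoms are numbered C1 (lactone carbonyl) to C22 along the chain, and (3Z,6Z)-nona-3,6-dien-1-ol, ethynylmagnesium bromide, both antipodes of the tartramide dioxaborolane, the IpcBH2–TMEDA adduct and (−)-MIB are taken as purchasable.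

**Route**

Step 1
Reactants: 1 cycloheptanone
Product: 3 cyclohept-1-en-1-yl trifluoromethanesulfonate, via lithium cyclohept-1-en-1-olate 2 (not isolated)
Conditions: LiN(i-Pr)2, THF, −78 °C; PhNTf2, −78 °C → rt; aq. NH4Cl
Reagents that add atoms: N-phenylbis(trifluoromethanesulfonimide), O=S(=O)(N(c1ccccc1)S(=O)(=O)C(F)(F)F)C(F)(F)F
Why: Enol triflate formation: the symmetrical ketone gives a single lithium enolate, which is O-sulfonylated by the triflimide.

Step 2
Reactants: 3 cyclohept-1-en-1-yl trifluoromethanesulfonate; 4 methyl acrylate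
Product: 5 methyl (2E)-3-(cyclohept-1-en-1-yl)prop-2-enoate
Conditions: Pd(OAc)2 (cat.), PPh3, Et3N, DMF, 70 °C
Reagents that add atoms: none
Why: Heck reaction: the alkenyl triflate adds oxidatively to zerovalent palladium formed from Pd(OAc)2 and PPh3, and syn carbopalladation of the acrylate followed by syn β-hydride elimination should give the E-dienoate and form the C7–C8 bond.

Step 3
Reactants: 5 methyl (2E)-3-(cyclohept-1-en-1-yl)prop-2-enoate
Product: 6 (2E)-3-(cyclohept-1-en-1-yl)prop-2-en-1-ol
Conditions: i-Bu2AlH, CH2Cl2, −78 °C; aq. potassium sodium tartrate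
Reagents that add atoms: none
Why: 1,2-Reduction of the conjugated ester by i-Bu2AlH at low temperature stops at the allylic alcohol and leaves the diene alone.

Step 4
Reactants: 6 (2E)-3-(cyclohept-1-en-1-yl)prop-2-en-1-ol; 7 diiodomethane
Product: 8 [(1R,2R)-2-(cyclohept-1-en-1-yl)cyclopropyl]methanol
Conditions: Et2Zn, 7, DME, CH2Cl2, −10 °C [gives Zn(CH2I)2·DME]; (4S,5S)-2-butyl-N,N,N′,N′-tetramethyl-1,3,2-dioxaborolane-4,5-dicarboxamide, 6, −10 °C → rt
Reagents that add atoms: none
Why: Charette asymmetric Simmons–Smith cyclopropanation: the zinc alkoxide of 6 is bound by the amide-bearing boronate, which delivers the methylene of Zn(CH2I)2 only to the neighbouring C8=C10 alkene (the ring alkene has no directing group), stereospecifically trans from the E-alkene and, with the (4S,5S)-ligand, on the face that gives 8R,10R, the mirror image of the outcome established for E-allylic alcohols with the (4R,5R)-ligand.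

Step 5
Reactants: 8 [(1R,2R)-2-(cyclohept-1-en-1-yl)cyclopropyl]methanol
Product: 9 tert-butyl{[(1R,2R)-2-(cyclohept-1-en-1-yl)cyclopropyl]methoxy}diphenylsilane
Conditions: t-BuPh2SiCl, imidazole, CH2Cl2, rt
Reagents that add atoms: tert-butyl(chloro)diphenylsilane, CC(C)(C)[Si](Cl)(c1ccccc1)c1ccccc1
Why: Silylation of the primary alcohol; the tert-butyldiphenylsilyl ether is chosen because it withstands borane, alkaline peroxide, periodinane and buffered peracid.

Step 6
Reactants: 9 tert-butyl{[(1R,2R)-2-(cyclohept-1-en-1-yl)cyclopropyl]methoxy}diphenylsilane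
Product: 11 (1S,2R)-2-[(1R,2R)-2-{[tert-butyl(diphenyl)silyl]oxymethyl}cyclopropyl]cycloheptan-1-ol, via cycloheptyl(isopinocampheyl)borane 10 (not isolated)
Conditions: IpcBH2 [from (+)-α-pinene, freed beforehand from its TMEDA adduct with BF3·OEt2], THF, −25 °C; NaOH, H2O2, 0 °C → rt
Reagents that add atoms: hydrogen peroxide, OO
Why: Asymmetric hydroboration–oxidation: boron adds to the less substituted ring carbon C1 and hydrogen to C7 on the same face, oxidation with retention gives the trans alcohol, and the pinene-derived reagent should pick the face in the sense known for 1-substituted cycloalkenes (S carbinol, hence 7R), the minor trans diastereomer being separable because the cyclopropane centres are fixed.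

Step 7
Reactants: 11 (1S,2R)-2-[(1R,2R)-2-{[tert-butyl(diphenyl)silyl]oxymethyl}cyclopropyl]cycloheptan-1-ol
Product: 12 (2R)-2-[(1R,2R)-2-{[tert-butyl(diphenyl)silyl]oxymethyl}cyclopropyl]cycloheptan-1-one
Conditions: Dess–Martin periodinane, NaHCO3, CH2Cl2, 0 °C → rt
Reagents that add atoms: none
Why: Dess–Martin oxidation of the secondary alcohol under bicarbonate buffer is neutral and non-enolising, so the C7 centre next to the new carbonyl should survive.

Step 8
Reactants: 12 (2R)-2-[(1R,2R)-2-{[tert-butyl(diphenyl)silyl]oxymethyl}cyclopropyl]cycloheptan-1-one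
Product: 14 (8R)-8-[(1R,2R)-2-{[tert-butyl(diphenyl)silyl]oxymethyl}cyclopropyl]oxocan-2-one, via Criegee adduct 13 (not isolated)
Conditions: (CF3CO)2O, H2O2·urea, Na2HPO4, CH2Cl2, 0 °C
Reagents that add atoms: trifluoroperacetic acid, OOC(=O)C(F)(F)F (made in the flask from trifluoroacetic anhydride, O=C(OC(=O)C(F)(F)F)C(F)(F)F, and urea–hydrogen peroxide, OO.NC(N)=O)
Why: The peracid adds to the carbonyl of 12 to give the tetrahedral Criegee adduct 13, and C7, aligned antiperiplanar to the O–O bond, shifts from C1 to the proximal peroxide oxygen with loss of trifluoroacetate, which creates the O–C7 bond. This is a Baeyer–Villiger oxidation, the closest precedent being the conversion of 2-alkylcycloheptanones into 8-alkyloxocan-2-ones. The eight-membered lactone is closed by ring expansion, a one-atom oxygen insertion into the existing seven-membered carbocycle through a concerted 1,2-shift, and not by an end-to-end cyclisation. No new stereocentre is formed; the C7 centre set in step 6 is carried over with retention because the migrating carbon stays bonded throughout the shift. The step needs migration of C7 in preference to C2, which the substrate secures because C7 is secondary and carries the cyclopropyl group that stabilises the positive character of the migrating carbon, whereas C2 is a plain methylene. It also needs C7 to stay configurationally intact next to the ketone, which the fast oxidant, the Na2HPO4 buffer and the low temperature should ensure; the silyl ether and the cyclopropane are inert and no alkene is present yet.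

Step 9
Reactants: 14 (8R)-8-[(1R,2R)-2-{[tert-butyl(diphenyl)silyl]oxymethyl}cyclopropyl]oxocan-2-one
Product: 15 (8R)-8-[(1R,2R)-2-(hydroxymethyl)cyclopropyl]oxocan-2-one
Conditions: Bu4NF, AcOH, THF, rt
Reagents that add atoms: none
Why: Fluoride-induced Si–O cleavage; acetic acid buffering keeps the medium non-basic so that the eight-membered lactone is not opened.

Step 10
Reactants: 15 (8R)-8-[(1R,2R)-2-(hydroxymethyl)cyclopropyl]oxocan-2-one
Product: 16 (1R,2R)-2-[(2R)-8-oxooxocan-2-yl]cyclopropane-1-carbaldehyde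
Conditions: Dess–Martin periodinane, NaHCO3, CH2Cl2, 0 °C → rt
Reagents that add atoms: none
Why: Dess–Martin oxidation of the primary alcohol to the aldehyde; the trans-disubstituted cyclopropane carbon next to the formyl group is already in its stable arrangement and the lactone is inert.

Step 11
Reactants: 17 (3Z,6Z)-nona-3,6-dien-1-ol
Product: 18 (3Z,6Z)-nona-3,6-dienal
Conditions: Dess–Martin periodinane, NaHCO3, CH2Cl2, 0 °C; crude product used at once
Reagents that add atoms: none
Why: Buffered Dess–Martin oxidation gives the β,γ-unsaturated aldehyde without acid or base that would move the 3Z alkene into conjugation.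

Step 12
Reactants: 18 (3Z,6Z)-nona-3,6-dienal; 19 ethynylmagnesium bromide
Product: 20 rac-(5Z,8Z)-undeca-5,8-dien-1-yn-3-ol
Conditions: 19, THF, −78 °C; aq. NH4Cl
Reagents that add atoms: none
Why: Grignard 1,2-addition of the acetylide at −78 °C should be faster than enolisation of the sensitive aldehyde and forms the C13–C14 bond; the carbinol is racemic at this stage.

Step 13
Reactants: 20 rac-(5Z,8Z)-undeca-5,8-dien-1-yn-3-ol
Product: 21 (3S,5Z,8Z)-undeca-5,8-dien-1-yn-3-yl acetate
Conditions: immobilised Candida antarctica lipase B, vinyl acetate, hexane, 30 °C, stopped before half conversion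
Reagents that add atoms: vinyl acetate, C=COC(C)=O
Why: Lipase-catalysed kinetic resolution by irreversible transesterification: the enzyme should acylate the enantiomer whose small ethynyl group fits the medium pocket, which is the 3S alcohol, so C14 is set here and the unreacted 3R enantiomer of 20 is removed on silica.

Step 14
Reactants: 21 (3S,5Z,8Z)-undeca-5,8-dien-1-yn-3-yl acetate
Product: 22 (3S,5Z,8Z)-undeca-5,8-dien-1-yn-3-ol
Conditions: K2CO3, MeOH, 0 °C
Reagents that add atoms: none
Why: Base-catalysed methanolysis of the acetate (transesterification) breaks only the acyl C–O bond, so the C14 configuration is kept.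

Step 15
Reactants: 22 (3S,5Z,8Z)-undeca-5,8-dien-1-yn-3-ol
Product: 23 tert-butyldimethyl{[(3S,5Z,8Z)-undeca-5,8-dien-1-yn-3-yl]oxy}silane
Conditions: t-BuMe2SiCl, imidazole, DMF, rt
Reagents that add atoms: tert-butyl(chloro)dimethylsilane, CC(C)(C)[Si](C)(C)Cl
Why: Silylation of the secondary alcohol; the tert-butyldimethylsilyl ether tolerates borane and organozinc reagents and can be removed at the end without acid.

Step 16
Reactants: 23 tert-butyldimethyl{[(3S,5Z,8Z)-undeca-5,8-dien-1-yn-3-yl]oxy}silane; 16 (1R,2R)-2-[(2R)-8-oxooxocan-2-yl]cyclopropane-1-carbaldehyde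
Product: 26 (8R)-8-[(1R,2R)-2-[(1S,2E,4S,6Z,9Z)-4-(tert-butyldimethylsilyloxy)-1-hydroxydodeca-2,6,9-trien-1-yl]cyclopropyl]oxocan-2-one, via alkenyl(dicyclohexyl)borane 24 (not isolated), via alkenyl(methyl)zinc 25 (not isolated)
Conditions: 23, Cy2BH (from BH3·SMe2 and cyclohexene), toluene, 0 °C → rt; Me2Zn, −78 °C; (2S)-(−)-3-exo-morpholinoisoborneol [(−)-MIB] (cat.), 16, −30 → 0 °C; aq. NH4Cl
Reagents that add atoms: none
Why: Catalytic asymmetric alkenylzinc addition: Cy2BH adds syn and anti-Markovnikov to the terminal alkyne (far faster than to the 1,2-disubstituted Z-alkenes), boron–zinc exchange keeps the E geometry, and the amino alcohol–zinc catalyst should deliver the alkenyl group to the Si face of the formyl group of 16, which sets 11S by reagent control while the lactone is inert to organozinc species.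

Step 17
Reactants: 26 (8R)-8-[(1R,2R)-2-[(1S,2E,4S,6Z,9Z)-4-(tert-butyldimethylsilyloxy)-1-hydroxydodeca-2,6,9-trien-1-yl]cyclopropyl]oxocan-2-one
Product: 27 (8R)-8-[(1R,2R)-2-[(1S,2E,4S,6Z,9Z)-1,4-dihydroxydodeca-2,6,9-trien-1-yl]cyclopropyl]oxocan-2-one
Conditions: Bu4NF, AcOH, THF, 0 °C → rt
Reagents that add atoms: none
Why: Buffered fluoride desilylation avoids both acid, which would ionise the allylic cyclopropylcarbinol at C11, and strong base, which would open the lactone, and should release the target.

**Compound list**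

1 | cycloheptanone | O=C1CCCCCC1 | starting material
2 | lithium cyclohept-1-en-1-olate | [Li]OC1=CCCCCC1 | intermediate (not isolated)
3 | cyclohept-1-en-1-yl trifluoromethanesulfonate | O=S(=O)(OC1=CCCCCC1)C(F)(F)F | intermediate
4 | methyl acrylate | C=CC(=O)OC | starting material
5 | methyl (2E)-3-(cyclohept-1-en-1-yl)prop-2-enoate | COC(=O)/C=C/C1=CCCCCC1 | intermediate
6 | (2E)-3-(cyclohept-1-en-1-yl)prop-2-en-1-ol | OC/C=C/C1=CCCCCC1 | intermediate
7 | diiodomethane | ICI | starting material
8 | [(1R,2R)-2-(cyclohept-1-en-1-yl)cyclopropyl]methanol | OC[C@@H]1C[C@H]1C1=CCCCCC1 | intermediate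
9 | tert-butyl{[(1R,2R)-2-(cyclohept-1-en-1-yl)cyclopropyl]methoxy}diphenylsilane | CC(C)(C)[Si](OC[C@@H]1C[C@H]1C1=CCCCCC1)(c1ccccc1)c1ccccc1 | intermediate
10 | {trans-2-[(1S,2R)-2-{[tert-butyl(diphenyl)silyl]oxymethyl}cyclopropyl]cycloheptyl}(isopinocampheyl)borane, boron in the place of the hydroxyl of 11 | C[C@H]1[C@H](B[C@H]3CCCCC[C@@H]3[C@@H]4C[C@H]4CO[Si](c5ccccc5)(c6ccccc6)C(C)(C)C)C[C@@H]2C[C@H]1C2(C)C | intermediate (not isolated)
11 | (1S,2R)-2-[(1R,2R)-2-{[tert-butyl(diphenyl)silyl]oxymethyl}cyclopropyl]cycloheptan-1-ol | O[C@H]1CCCCC[C@@H]1[C@@H]1C[C@H]1CO[Si](c1ccccc1)(c1ccccc1)C(C)(C)C | intermediate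
12 | (2R)-2-[(1R,2R)-2-{[tert-butyl(diphenyl)silyl]oxymethyl}cyclopropyl]cycloheptan-1-one | O=C1CCCCC[C@@H]1[C@@H]1C[C@H]1CO[Si](c1ccccc1)(c1ccccc1)C(C)(C)C | intermediate
13 | (2R)-1-hydroxy-2-[(1R,2R)-2-{[tert-butyl(diphenyl)silyl]oxymethyl}cyclopropyl]cycloheptyl trifluoroperacetate (Criegee adduct, C1 configuration open) | OC1(OOC(=O)C(F)(F)F)CCCCC[C@@H]1[C@@H]1C[C@H]1CO[Si](c1ccccc1)(c1ccccc1)C(C)(C)C | intermediate (not isolated)
14 | (8R)-8-[(1R,2R)-2-{[tert-butyl(diphenyl)silyl]oxymethyl}cyclopropyl]oxocan-2-one | O=C1CCCCC[C@H]([C@@H]2C[C@H]2CO[Si](c2ccccc2)(c2ccccc2)C(C)(C)C)O1 | intermediate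
15 | (8R)-8-[(1R,2R)-2-(hydroxymethyl)cyclopropyl]oxocan-2-one | O=C1CCCCC[C@H]([C@@H]2C[C@H]2CO)O1 | intermediate
16 | (1R,2R)-2-[(2R)-8-oxooxocan-2-yl]cyclopropane-1-carbaldehyde | O=C1CCCCC[C@H]([C@@H]2C[C@H]2C=O)O1 | intermediate
17 | (3Z,6Z)-nona-3,6-dien-1-ol | CC/C=C\C/C=C\CCO | starting material
18 | (3Z,6Z)-nona-3,6-dienal | CC/C=C\C/C=C\CC=O | intermediate
19 | ethynylmagnesium bromide | C#C[Mg]Br | starting material
20 | rac-(5Z,8Z)-undeca-5,8-dien-1-yn-3-ol | CC/C=C\C/C=C\CC(O)C#C | intermediate
21 | (3S,5Z,8Z)-undeca-5,8-dien-1-yn-3-yl acetate | CC/C=C\C/C=C\C[C@H](OC(C)=O)C#C | intermediate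
22 | (3S,5Z,8Z)-undeca-5,8-dien-1-yn-3-ol | CC/C=C\C/C=C\C[C@H](O)C#C | intermediate
23 | tert-butyldimethyl{[(3S,5Z,8Z)-undeca-5,8-dien-1-yn-3-yl]oxy}silane | CC/C=C\C/C=C\C[C@H](O[Si](C)(C)C(C)(C)C)C#C | intermediate
24 | [(1E,3S,5Z,8Z)-3-(tert-butyldimethylsilyloxy)undeca-1,5,8-trien-1-yl]dicyclohexylborane | CC/C=C\C/C=C\C[C@H](O[Si](C)(C)C(C)(C)C)/C=C/B(C1CCCCC1)C1CCCCC1 | intermediate (not isolated)
25 | [(1E,3S,5Z,8Z)-3-(tert-butyldimethylsilyloxy)undeca-1,5,8-trien-1-yl](methyl)zinc | CC/C=C\C/C=C\C[C@H](O[Si](C)(C)C(C)(C)C)/C=C/[Zn]C | intermediate (not isolated)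
26 | (8R)-8-[(1R,2R)-2-[(1S,2E,4S,6Z,9Z)-4-(tert-butyldimethylsilyloxy)-1-hydroxydodeca-2,6,9-trien-1-yl]cyclopropyl]oxocan-2-one | CC/C=C\C/C=C\C[C@H](O[Si](C)(C)C(C)(C)C)/C=C/[C@H](O)[C@@H]1C[C@H]1[C@H]1CCCCCC(=O)O1 | intermediate
27 | (8R)-8-[(1R,2R)-2-[(1S,2E,4S,6Z,9Z)-1,4-dihydroxydodeca-2,6,9-trien-1-yl]cyclopropyl]oxocan-2-one | CC/C=C\C/C=C\C[C@H](O)/C=C/[C@H](O)[C@@H]1C[C@H]1[C@H]1CCCCCC(=O)O1 | target

**Step count**

Total: 17 steps. Longest linear sequence: 12 steps (steps 1–10, 16 and 17); the side-chain branch is steps 11–15.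

**Steps most likely to fail**

Step 6. The two faces of the ring alkene may not be told apart well enough, because the resident cyclopropane centres and the pinene-derived borane may work against each other (mismatched double stereodifferentiation), and the hindered alkene may react sluggishly. The fallback gives up reagent control and sets out from 9. Hydroboration with BH3·SMe2 followed by NaOH/H2O2 should give 11 together with its trans diastereomer (1R,2S)-2-[(1R,2R)-2-{[tert-butyl(diphenyl)silyl]oxymethyl}cyclopropyl]cycloheptan-1-ol F1; the two are diastereomers and should part on silica. F1 is recycled: Dess–Martin oxidation would give the C7-epimeric ketone (2S)-2-[(1R,2R)-2-{[tert-butyl(diphenyl)silyl]oxymethyl}cyclopropyl]cycloheptan-1-one F2, whose only difference from 12 is the enolisable centre, and DBU in toluene should equilibrate F2 with 12. The pair is separated by chromatography and F2 is returned to the equilibration. The directly formed 11 continues through step 7, and the recycled material rejoins the route at 12.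

Step 16. Facial selectivity at the formyl group may be poor if the ligand has to work against the trans-cyclopropane and the remote C14 centre, and methyl transfer from zinc or slow hydroboration of the hindered alkyne may erode the addition. The fallback sets out from 23 and 16 and forms the same C11–C12 bond without relying on the addition for stereocontrol. Hydrozirconation of 23 with Cp2Zr(H)Cl and iodinolysis should give tert-butyl{[(1E,3S,5Z,8Z)-1-iodoundeca-1,5,8-trien-3-yl]oxy}dimethylsilane F3. Nozaki–Hiyama–Kishi coupling of F3 with 16 (CrCl2, catalytic NiCl2, DMSO, rt) would give 26 mixed with its C11 epimer (8R)-8-[(1R,2R)-2-[(1R,2E,4S,6Z,9Z)-4-(tert-butyldimethylsilyloxy)-1-hydroxydodeca-2,6,9-trien-1-yl]cyclopropyl]oxocan-2-one F4. Dess–Martin oxidation of the mixture converges on the enone (8R)-8-[(1R,2R)-2-[(2E,4S,6Z,9Z)-4-(tert-butyldimethylsilyloxy)dodeca-2,6,9-trienoyl]cyclopropyl]oxocan-2-one F5. Corey–Bakshi–Shibata reduction of F5 with 1-methyl-3,3-diphenyltetrahydro-1H,3H-pyrrolo[1,2-c][1,3,2]oxazaborole (enantiomer giving 26) and catecholborane in toluene at −78 °C should then give the 11S alcohol, provided one arm of the ketone acts as the larger group. The fallback rejoins the route at 26.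

Step 13. The lipase may discriminate poorly between the ethynyl group and the allylic methylene chain, and a resolution discards half of the material in any case. The fallback replaces resolution by asymmetric reduction and sets out from 18. Addition of LiC≡CSiMe3 in THF at −78 °C should give rac-(5Z,8Z)-1-(trimethylsilyl)undeca-5,8-dien-1-yn-3-ol F6, and buffered Dess–Martin oxidation the ynone (5Z,8Z)-1-(trimethylsilyl)undeca-5,8-dien-1-yn-3-one F7. Base-free Noyori transfer hydrogenation with Ru[(S,S)-TsDPEN](p-cymene) in i-PrOH should give (3S,5Z,8Z)-1-(trimethylsilyl)undeca-5,8-dien-1-yn-3-ol F8, the alkynyl group taking the place that an aryl group takes in the usual model. K2CO3 in MeOH then removes the C-silyl group, and the fallback rejoins the route at 22.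

**Further compounds**

F1 | step 6 | (1R,2S)-2-[(1R,2R)-2-{[tert-butyl(diphenyl)silyl]oxymethyl}cyclopropyl]cycloheptan-1-ol | O[C@@H]1CCCCC[C@H]1[C@@H]1C[C@H]1CO[Si](c1ccccc1)(c1ccccc1)C(C)(C)C
F2 | step 6 | (2S)-2-[(1R,2R)-2-{[tert-butyl(diphenyl)silyl]oxymethyl}cyclopropyl]cycloheptan-1-one | O=C1CCCCC[C@H]1[C@@H]1C[C@H]1CO[Si](c1ccccc1)(c1ccccc1)C(C)(C)C
F3 | step 16 | tert-butyl{[(1E,3S,5Z,8Z)-1-iodoundeca-1,5,8-trien-3-yl]oxy}dimethylsilane | CC/C=C\C/C=C\C[C@H](O[Si](C)(C)C(C)(C)C)/C=C/I
F4 | step 16 | (8R)-8-[(1R,2R)-2-[(1R,2E,4S,6Z,9Z)-4-(tert-butyldimethylsilyloxy)-1-hydroxydodeca-2,6,9-trien-1-yl]cyclopropyl]oxocan-2-one | CC/C=C\C/C=C\C[C@H](O[Si](C)(C)C(C)(C)C)/C=C/[C@@H](O)[C@@H]1C[C@H]1[C@H]1CCCCCC(=O)O1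
F5 | step 16 | (8R)-8-[(1R,2R)-2-[(2E,4S,6Z,9Z)-4-(tert-butyldimethylsilyloxy)dodeca-2,6,9-trienoyl]cyclopropyl]oxocan-2-one | CC/C=C\C/C=C\C[C@H](O[Si](C)(C)C(C)(C)C)/C=C/C(=O)[C@@H]1C[C@H]1[C@H]1CCCCCC(=O)O1
F6 | step 13 | rac-(5Z,8Z)-1-(trimethylsilyl)undeca-5,8-dien-1-yn-3-ol | CC/C=C\C/C=C\CC(O)C#C[Si](C)(C)C
F7 | step 13 | (5Z,8Z)-1-(trimethylsilyl)undeca-5,8-dien-1-yn-3-one | CC/C=C\C/C=C\CC(=O)C#C[Si](C)(C)C
F8 | step 13 | (3S,5Z,8Z)-1-(trimethylsilyl)undeca-5,8-dien-1-yn-3-ol | CC/C=C\C/C=C\C[C@H](O)C#C[Si](C)(C)C
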